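**Plan**

- Retrosynthesis: after adjusting the C4 silyl ether and the C9 carbinol (from a C9 ketone), the ring bond C10–C1 of the cycloheptane is cut as an aldol. The ring carries the array C9(O)–C10(CH3)–C1(OH)–C2(=O), a β‑hydroxy ketone whose acceptor carbon C1 is the inner carbonyl of a 1,2‑diketone.
- Further cuts: C1/C2 diketone from a C1=C2 alkene (dihydroxylation, oxidation); the C5–O ester (Mitsunobu); C5–C1 (alkenylzinc plus aldehyde); C6–C7 and the lactone C–O bond (indium Barbier 2‑(alkoxycarbonyl)allylation, lactonisation).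
- Forward order: the cis α‑methylene‑γ‑butyrolactone is made first, the side chain and ester are attached, and the seven‑membered carbocycle is closed last. The C9 allyl silyl ether is both protecting group and latent C9=C10 enol silane; C9 stays at the ketone level through the closure.
- Stereochemistry: C4 and the ester centre are bought. C6 comes from (S)‑glyceraldehyde acetonide (Felkin–Anh; that centre is then excised), C7 from the chair Barbier transition state, C5 from Felkin–Anh addition followed by Mitsunobu inversion. C1 and C10 are set together in the ring closure, C9 by C1–OH‑directed reduction.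

Key step: step 12

Remark (numbering used in names): lactone C12(=O)–O–C6, C11(=C13H2), C7; carbocycle C7–C8–C9–C10–C1–C5–C6; C14 = methyl on C10; side chain C2(=O)–C3H2–C4H(OH)–C15H3; TBS = tert‑butyldimethylsilyl, TIPS = triisopropylsilyl.

Remark (assumption): 1 is used as the racemate, so C9 is carried as an inconsequential pair of epimers (drawn without descriptor) until it becomes sp2 in step 12.

**Route**

Step 1
Reactants: 1 ethyl 3-hydroxypent-4-enoate (racemic)
Product: 2 ethyl 3-(tert-butyldimethylsilyloxy)pent-4-enoate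
Conditions: TBSCl, imidazole, DMF, rt
Reagents that add atoms: tert-butyldimethylsilyl chloride, CC(C)(C)[Si](C)(C)Cl
Why: Standard silyl ether formation on a secondary allylic alcohol; this TBS ether later serves as the latent C9 enol silane.

Step 2
Reactants: 2 ethyl 3-(tert-butyldimethylsilyloxy)pent-4-enoate
Product: 3 3-(tert-butyldimethylsilyloxy)pent-4-enal
Conditions: i-Bu2AlH (1.05 equiv), CH2Cl2, −78 °C; Rochelle salt work-up
Reagents that add atoms: none
Why: Partial ester reduction stops at the aldehyde because the tetrahedral aluminium hemiacetal is stable at −78 °C.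

Step 3
Reactants: 3 3-(tert-butyldimethylsilyloxy)pent-4-enal; 4 methyl acrylate
Product: 5 methyl 5-(tert-butyldimethylsilyloxy)-3-hydroxy-2-methylidenehept-6-enoate (diastereomer mixture)
Conditions: DABCO, methyl acrylate (excess, neat), rt
Reagents that add atoms: none
Why: Morita–Baylis–Hillman reaction of an aliphatic aldehyde with an acrylate; the new carbinol centre is removed in step 4.

Step 4
Reactants: 5 methyl 5-(tert-butyldimethylsilyloxy)-3-hydroxy-2-methylidenehept-6-enoate
Product: 6 methyl (2Z)-2-(bromomethyl)-5-(tert-butyldimethylsilyloxy)hepta-2,6-dienoate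
Conditions: NBS, Me2S, CH2Cl2, 0 °C to rt
Reagents that add atoms: N-bromosuccinimide, O=C1CCC(=O)N1Br
Why: Corey–Kim-type activation of the Baylis–Hillman alcohol and SN2′ attack of bromide transpose the allyl system and should give the thermodynamically favoured (Z)-2-(bromomethyl)enoate.

Step 5
Reactants: 6 methyl (2Z)-2-(bromomethyl)-5-(tert-butyldimethylsilyloxy)hepta-2,6-dienoate; 7 (S)-2,2-dimethyl-1,3-dioxolane-4-carbaldehyde
Product: 9 cis-lactone acetonide (4S,5R)-4-[2-(tert-butyldimethylsilyloxy)but-3-enyl]-5-[(4S)-2,2-dimethyl-1,3-dioxolan-4-yl]-3-methylideneoxolan-2-one, via hydroxy ester 8 (not isolated)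
Conditions: In powder, THF/H2O (1:1), rt; then PPTS (cat.), toluene, 50 °C
Reagents that add atoms: none
Why: Indium-mediated Barbier 2-(alkoxycarbonyl)allylation: the allylindium reacts through its γ-carbon in a chair transition state (6,7-syn from the Z reagent, hence the cis lactone) on the Felkin–Anh face of the α-alkoxy aldehyde (new C6–O anti to the dioxolane C–O), and acid then closes the γ-lactone.

Step 6
Reactants: 9 cis-lactone acetonide
Product: 11 (2R,3S)-3-[2-(tert-butyldimethylsilyloxy)but-3-enyl]-4-methylidene-5-oxooxolane-2-carbaldehyde, via lactone diol 10 (not isolated)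
Conditions: H5IO6, EtOAc, rt
Reagents that add atoms: none
Why: Periodic acid hydrolyses the terminal acetonide and cleaves the liberated 1,2-diol in one pot (Malaprade glycol cleavage) under non-basic conditions that should not epimerise C6.

Step 7
Reactants: 12 (R)-pent-4-yn-2-ol
Product: 13 (R)-4-(triisopropylsilyloxy)pent-1-yne
Conditions: TIPSOTf, 2,6-lutidine, CH2Cl2, 0 °C
Reagents that add atoms: triisopropylsilyl triflate, CC(C)[Si](C(C)C)(C(C)C)OS(=O)(=O)C(F)(F)F
Why: Silylation of a secondary alcohol with the silyl triflate; TIPS is chosen so that it outlasts the TBS ether at C9.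

Step 8
Reactants: 13 (R)-4-(triisopropylsilyloxy)pent-1-yne; 11 lactone aldehyde
Product: 16 allylic alcohol (4S,5R)-4-[2-(tert-butyldimethylsilyloxy)but-3-enyl]-5-[(1S,2E,5R)-1-hydroxy-5-(triisopropylsilyloxy)hex-2-enyl]-3-methylideneoxolan-2-one, via alkenylzirconocene chloride 14 (not isolated), via alkenylmethylzinc 15 (not isolated)
Conditions: Cp2Zr(H)Cl, CH2Cl2, rt; Me2Zn, −65 °C; then 11, −65 to 0 °C; aq. NH4Cl
Reagents that add atoms: Cp2Zr(H)Cl, [H][Zr](Cl)(C1C=CC=C1)C1C=CC=C1 (only its hydride hydrogen stays in 16; the zirconium fragment is present in 14 only); dimethylzinc, C[Zn]C (present in 15 only)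
Why: syn-Hydrozirconation of the terminal alkyne, zirconium-to-zinc transmetalation and 1,2-addition of the (E)-alkenylzinc to the aldehyde; Felkin–Anh attack anti to the ring C6–O bond should give the 5,6-erythro (5S) alcohol.

Step 9
Reactants: 16 allylic alcohol (5S); 17 (S)-2-methylbutanoic acid
Product: 18 allylic ester (1R,2E,5R)-1-[(2R,3S)-3-[2-(tert-butyldimethylsilyloxy)but-3-enyl]-4-methylidene-5-oxooxolan-2-yl]-5-(triisopropylsilyloxy)hex-2-enyl (2S)-2-methylbutanoate
Conditions: PPh3, DIAD, THF, 0 °C to rt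
Reagents that add atoms: none
Why: Mitsunobu esterification displaces the oxyphosphonium at the activated allylic carbinol by SN2 with inversion, so that C5 acquires the configuration of the target together with its ester.

Step 10
Reactants: 18 allylic ester
Product: 19 diol (1R,2S,3R,5R)-1-[(2R,3S)-3-[2-(tert-butyldimethylsilyloxy)but-3-enyl]-4-methylidene-5-oxooxolan-2-yl]-2,3-dihydroxy-5-(triisopropylsilyloxy)hexyl (2S)-2-methylbutanoate
Conditions: K2OsO2(OH)4 (cat.), (DHQD)2PHAL (cat.), NMO, acetone/H2O, 0 °C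
Reagents that add atoms: N-methylmorpholine N-oxide, C[N+]1([O-])CCOCC1; water, O
Why: Ligand-accelerated osmium-catalysed syn-dihydroxylation (Sharpless type) should prefer the trans-disubstituted C1=C2 alkene over the hindered monosubstituted allyl silyl ether and the electron-poor α-methylene lactone; the two new carbinol centres (face set by the ligand) are erased in step 11 and the neutral NMO conditions limit acyl migration.

Step 11
Reactants: 19 diol
Product: 20 1,2-diketone (1S,5R)-1-[(2R,3S)-3-[2-(tert-butyldimethylsilyloxy)but-3-enyl]-4-methylidene-5-oxooxolan-2-yl]-2,3-dioxo-5-(triisopropylsilyloxy)hexyl (2S)-2-methylbutanoate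
Conditions: IBX, DMSO, rt
Reagents that add atoms: none
Why: IBX oxidises both hydroxyls of a vicinal diol to the 1,2-diketone without C–C cleavage, under neutral conditions that leave the acidic C3 and C5 hydrogens alone.

Step 12
Reactants: 20 1,2-diketone
Product: 22 keto aldol (3aS,6R,7S,8S,8aR)-7-hydroxy-6-methyl-3-methylidene-2,5-dioxo-7-[(3R)-3-(triisopropylsilyloxy)butanoyl]octahydro-2H-cyclohepta[b]furan-8-yl (2S)-2-methylbutanoate, via silyl enol ether 21 (not isolated)
Conditions: [Ir(cod)(PMePh2)2]PF6 (cat., activated with H2, then degassed), CH2Cl2, rt; then [Cu((R,R)-t-Bu-box)](OTf)2 (1.1 equiv; box = 2,2′-(propane-2,2-diyl)bis(4-tert-butyl-4,5-dihydrooxazole)), −78 to −40 °C; aq. NH4Cl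
Reagents that add atoms: none
Why: The cationic iridium hydride moves the terminal C10=C14 double bond of the allyl silyl ether next to oxygen (1,3-hydrogen shift) and so gives enol silane 21 regiospecifically at C9=C10; the divalent copper complex then binds the C1/C2 1,2-diketone as a five-membered chelate and C10 adds to C1 in a Mukaiyama aldol. The closest known reactions are the iridium-catalysed isomerisation of allyl silyl ethers to silyl enol ethers and the bis(oxazoline)copper-mediated Mukaiyama aldol addition of enol silanes to pyruvates and 1,2-diketones. The cycloheptane closes in the 7-(enolendo)-exo-trig mode. C1 is controlled by the tert-butyl groups of the (R,R) ligand, which screen one face of the square-planar chelate, and the substrate should reinforce this because attack on the other face would align the C1=O and C5–O dipoles (Cornforth argument), so the new hydroxyl ends trans to the C5 ester. C10 is set in the open transition state of this catalyst system, which gives the syn methyl/hydroxyl adduct from either enol silane geometry (here methyl cis to the C1 hydroxyl), and the centre stays epimerisable next to the C9 ketone toward this arrangement with methyl trans to the C2 acyl branch. The step needs enolisation toward C10 only (secured by the position of the allyl ether and the absence of base, so C3–H, C5–H and C8 stay untouched), attack at C1 and not C2 (seven- against eight-membered ring), and no Michael closure onto the α-methylene lactone (secured because only the bidentate diketone is activated by copper).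

Step 13
Reactants: 22 keto aldol
Product: 23 (3aS,5R,6S,7S,8S,8aR)-5,7-dihydroxy-6-methyl-3-methylidene-2-oxo-7-[(3R)-3-(triisopropylsilyloxy)butanoyl]octahydro-2H-cyclohepta[b]furan-8-yl (2S)-2-methylbutanoate
Conditions: Me4NBH(OAc)3, MeCN/AcOH (1:1), −30 °C
Reagents that add atoms: none
Why: Saksena–Evans hydroxyl-directed reduction: the C1 hydroxyl exchanges onto boron and delivers hydride internally to the β-carbonyl C9 through a six-membered chair on the C1–O face, which should give the 1,3-trans (9R) diol, while the C2 ketone is reachable only through a strained five-membered delivery and C4–O is silylated.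

Step 14
Reactants: 23 silyl ether
Product: 24 (3aS,5R,6S,7S,8S,8aR)-5,7-dihydroxy-7-[(3R)-3-hydroxybutanoyl]-6-methyl-3-methylidene-2-oxooctahydro-2H-cyclohepta[b]furan-8-yl (2S)-2-methylbutanoate (CNP0291806.4)
Conditions: HF·pyridine, THF, 0 °C to rt
Reagents that add atoms: none
Why: Fluoride-mediated cleavage of the remaining silyl ether under mildly acidic conditions that the α-ketol, the β-hydroxy ketone and the α-methylene lactone should tolerate.

**Compound list**

1 | ethyl 3-hydroxypent-4-enoate (racemic) | CCOC(=O)CC(O)C=C | starting material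
2 | ethyl 3-(tert-butyldimethylsilyloxy)pent-4-enoate | CCOC(=O)CC(O[Si](C)(C)C(C)(C)C)C=C | intermediate
3 | 3-(tert-butyldimethylsilyloxy)pent-4-enal | O=CCC(O[Si](C)(C)C(C)(C)C)C=C | intermediate
4 | methyl acrylate | C=CC(=O)OC | starting material
5 | methyl 5-(tert-butyldimethylsilyloxy)-3-hydroxy-2-methylidenehept-6-enoate | COC(=O)C(=C)C(O)CC(O[Si](C)(C)C(C)(C)C)C=C | intermediate
6 | methyl (2Z)-2-(bromomethyl)-5-(tert-butyldimethylsilyloxy)hepta-2,6-dienoate | COC(=O)/C(CBr)=C/CC(O[Si](C)(C)C(C)(C)C)C=C | intermediate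
7 | (S)-2,2-dimethyl-1,3-dioxolane-4-carbaldehyde | O=C[C@@H]1COC(C)(C)O1 | starting material
8 | methyl (3S,4R)-3-[2-(tert-butyldimethylsilyloxy)but-3-enyl]-4-[(4S)-2,2-dimethyl-1,3-dioxolan-4-yl]-4-hydroxy-2-methylidenebutanoate | COC(=O)C(=C)[C@@H]([C@@H](O)[C@@H]1COC(C)(C)O1)CC(O[Si](C)(C)C(C)(C)C)C=C | intermediate (not isolated)
9 | (4S,5R)-4-[2-(tert-butyldimethylsilyloxy)but-3-enyl]-5-[(4S)-2,2-dimethyl-1,3-dioxolan-4-yl]-3-methylideneoxolan-2-one | C=C1C(=O)O[C@@H]([C@@H]2COC(C)(C)O2)[C@H]1CC(O[Si](C)(C)C(C)(C)C)C=C | intermediate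
10 | (4S,5R)-4-[2-(tert-butyldimethylsilyloxy)but-3-enyl]-5-[(1S)-1,2-dihydroxyethyl]-3-methylideneoxolan-2-one | C=C1C(=O)O[C@@H]([C@@H](O)CO)[C@H]1CC(O[Si](C)(C)C(C)(C)C)C=C | intermediate (not isolated)
11 | (2R,3S)-3-[2-(tert-butyldimethylsilyloxy)but-3-enyl]-4-methylidene-5-oxooxolane-2-carbaldehyde | C=C1C(=O)O[C@@H](C=O)[C@H]1CC(O[Si](C)(C)C(C)(C)C)C=C | intermediate
12 | (R)-pent-4-yn-2-ol | C#CC[C@@H](C)O | starting material
13 | (R)-4-(triisopropylsilyloxy)pent-1-yne | C#CC[C@@H](C)O[Si](C(C)C)(C(C)C)C(C)C | intermediate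
14 | chlorobis(cyclopentadienyl)[(1E,4R)-4-(triisopropylsilyloxy)pent-1-enyl]zirconium | Cl[Zr](/C=C/C[C@@H](C)O[Si](C(C)C)(C(C)C)C(C)C)(C1C=CC=C1)C1C=CC=C1 | intermediate (not isolated)
15 | methyl[(1E,4R)-4-(triisopropylsilyloxy)pent-1-enyl]zinc | C[Zn]/C=C/C[C@@H](C)O[Si](C(C)C)(C(C)C)C(C)C | intermediate (not isolated)
16 | (4S,5R)-4-[2-(tert-butyldimethylsilyloxy)but-3-enyl]-5-[(1S,2E,5R)-1-hydroxy-5-(triisopropylsilyloxy)hex-2-enyl]-3-methylideneoxolan-2-one | C=C1C(=O)O[C@@H]([C@@H](O)/C=C/C[C@@H](C)O[Si](C(C)C)(C(C)C)C(C)C)[C@H]1CC(O[Si](C)(C)C(C)(C)C)C=C | intermediate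
17 | (S)-2-methylbutanoic acid | CC[C@H](C)C(=O)O | starting material
18 | (1R,2E,5R)-1-[(2R,3S)-3-[2-(tert-butyldimethylsilyloxy)but-3-enyl]-4-methylidene-5-oxooxolan-2-yl]-5-(triisopropylsilyloxy)hex-2-enyl (2S)-2-methylbutanoate | C=C1C(=O)O[C@@H]([C@H](OC(=O)[C@@H](C)CC)/C=C/C[C@@H](C)O[Si](C(C)C)(C(C)C)C(C)C)[C@H]1CC(O[Si](C)(C)C(C)(C)C)C=C | intermediate
19 | (1R,2S,3R,5R)-1-[(2R,3S)-3-[2-(tert-butyldimethylsilyloxy)but-3-enyl]-4-methylidene-5-oxooxolan-2-yl]-2,3-dihydroxy-5-(triisopropylsilyloxy)hexyl (2S)-2-methylbutanoate | C=C1C(=O)O[C@@H]([C@H](OC(=O)[C@@H](C)CC)[C@@H](O)[C@H](O)C[C@@H](C)O[Si](C(C)C)(C(C)C)C(C)C)[C@H]1CC(O[Si](C)(C)C(C)(C)C)C=C | intermediate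
20 | (1S,5R)-1-[(2R,3S)-3-[2-(tert-butyldimethylsilyloxy)but-3-enyl]-4-methylidene-5-oxooxolan-2-yl]-2,3-dioxo-5-(triisopropylsilyloxy)hexyl (2S)-2-methylbutanoate | C=C1C(=O)O[C@@H]([C@H](OC(=O)[C@@H](C)CC)C(=O)C(=O)C[C@@H](C)O[Si](C(C)C)(C(C)C)C(C)C)[C@H]1CC(O[Si](C)(C)C(C)(C)C)C=C | intermediate
21 | isomer of 20 with the C9 allyl silyl ether turned into the (Z)-C9=C10 tert-butyldimethylsilyl enol ether | C=C1C(=O)O[C@@H]([C@H](OC(=O)[C@@H](C)CC)C(=O)C(=O)C[C@@H](C)O[Si](C(C)C)(C(C)C)C(C)C)[C@H]1C/C(O[Si](C)(C)C(C)(C)C)=C/C | intermediate (not isolated)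
22 | (3aS,6R,7S,8S,8aR)-7-hydroxy-6-methyl-3-methylidene-2,5-dioxo-7-[(3R)-3-(triisopropylsilyloxy)butanoyl]octahydro-2H-cyclohepta[b]furan-8-yl (2S)-2-methylbutanoate | C=C1C(=O)O[C@@H]2[C@H]1CC(=O)[C@H](C)[C@@](O)(C(=O)C[C@@H](C)O[Si](C(C)C)(C(C)C)C(C)C)[C@H]2OC(=O)[C@@H](C)CC | intermediate
23 | (3aS,5R,6S,7S,8S,8aR)-5,7-dihydroxy-6-methyl-3-methylidene-2-oxo-7-[(3R)-3-(triisopropylsilyloxy)butanoyl]octahydro-2H-cyclohepta[b]furan-8-yl (2S)-2-methylbutanoate | C=C1C(=O)O[C@@H]2[C@H]1C[C@@H](O)[C@H](C)[C@@](O)(C(=O)C[C@@H](C)O[Si](C(C)C)(C(C)C)C(C)C)[C@H]2OC(=O)[C@@H](C)CC | intermediate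
24 | (3aS,5R,6S,7S,8S,8aR)-5,7-dihydroxy-7-[(3R)-3-hydroxybutanoyl]-6-methyl-3-methylidene-2-oxooctahydro-2H-cyclohepta[b]furan-8-yl (2S)-2-methylbutanoate | C=C1C(=O)O[C@@H]2[C@H]1C[C@@H](O)[C@H](C)[C@@](O)(C(=O)C[C@@H](C)O)[C@H]2OC(=O)[C@@H](C)CC | target

**Step count and risks**

Total step count: 14. Longest linear sequence: 13 (steps 1–6 and 8–14; step 7 is the side branch).

Steps most likely to fail:

1. Step 12. What may go wrong: a mismatched pairing of ligand and substrate could give poor facial selectivity at C1 (or the wrong C10 epimer), or the enol silane could close onto the α-methylene lactone in a Michael sense instead of onto C1. Fallback: a closed, metal-bound enolate replaces the open Mukaiyama transition state. It sets out from 20. HF·pyridine buffered with pyridine at 0 °C should remove only the allylic TBS ether (TIPS stays) to give the allylic alcohol F1. Dess–Martin oxidation gives the vinyl ketone F2. TiCl4/n-Bu4NI at −78 °C adds iodide to the enone and generates a (Z)-titanium enolate that closes on C1 through a chelated six-membered transition state to the iodo aldol F3. Bu3SnH/Et3B then replaces iodine by hydrogen and the route is rejoined at 22.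

2. Step 10. What may go wrong: poor site selectivity of the osmylation among the three alkenes, or migration of the C5 acyl group onto the new diol. Fallback: hydroxyl-directed oxidation before the ester is introduced. It sets out from 16. VO(acac)2/t-BuOOH epoxidises only the double bond of the allylic alcohol and gives the epoxy alcohol F4. Mitsunobu esterification with 17 gives the inverted epoxy ester F5. Acid-catalysed hydrolysis (HClO4, THF/H2O) opens the epoxide to the anti diol F6, and IBX oxidation rejoins the route at 20.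

3. Step 13. What may go wrong: competing reduction of the C2 ketone of the α-ketol, or slow exchange of the tertiary hydroxyl onto boron so that undirected hydride attack gives the wrong C9 configuration. Fallback: intramolecular hydrosilylation in place of borohydride delivery. It sets out from 22. (i-Pr)2SiHCl/imidazole gives the hydridosilyl ether F7. Catalytic SnCl4 at −80 °C delivers the silicon hydride to the C9 ketone through a six-membered chair and gives the 1,3-trans siladioxane F8. HF·pyridine cleaves the silylene together with the TIPS ether and the route is rejoined at 24.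

**Further compounds**

F1 | step 12 | allylic alcohol (20 without the TBS group) | C=C1C(=O)O[C@@H]([C@H](OC(=O)[C@@H](C)CC)C(=O)C(=O)C[C@@H](C)O[Si](C(C)C)(C(C)C)C(C)C)[C@H]1CC(O)C=C
F2 | step 12 | vinyl ketone (C9 enone) | C=C1C(=O)O[C@@H]([C@H](OC(=O)[C@@H](C)CC)C(=O)C(=O)C[C@@H](C)O[Si](C(C)C)(C(C)C)C(C)C)[C@H]1CC(=O)C=C
F3 | step 12 | iodo aldol (22 with CH2I in place of the C10 methyl) | C=C1C(=O)O[C@@H]2[C@H]1CC(=O)[C@H](CI)[C@@](O)(C(=O)C[C@@H](C)O[Si](C(C)C)(C(C)C)C(C)C)[C@H]2OC(=O)[C@@H](C)CC
F4 | step 10 | epoxy alcohol (trans C1–C2 epoxide of 16; facial isomers at C1/C2 not specified) | C=C1C(=O)O[C@@H]([C@@H](O)C2OC2C[C@@H](C)O[Si](C(C)C)(C(C)C)C(C)C)[C@H]1CC(O[Si](C)(C)C(C)(C)C)C=C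
F5 | step 10 | epoxy ester (C5 inverted; C1/C2 as in F4) | C=C1C(=O)O[C@@H]([C@H](OC(=O)[C@@H](C)CC)C2OC2C[C@@H](C)O[Si](C(C)C)(C(C)C)C(C)C)[C@H]1CC(O[Si](C)(C)C(C)(C)C)C=C
F6 | step 10 | anti diol (C1/C2 diastereomer of 19; C1/C2 not specified) | C=C1C(=O)O[C@@H]([C@H](OC(=O)[C@@H](C)CC)C(O)C(O)C[C@@H](C)O[Si](C(C)C)(C(C)C)C(C)C)[C@H]1CC(O[Si](C)(C)C(C)(C)C)C=C
F7 | step 13 | C1 diisopropylsilyl (Si–H) ether of 22 | C=C1C(=O)O[C@@H]2[C@H]1CC(=O)[C@H](C)[C@@](O[SiH](C(C)C)C(C)C)(C(=O)C[C@@H](C)O[Si](C(C)C)(C(C)C)C(C)C)[C@H]2OC(=O)[C@@H](C)CC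
F8 | step 13 | C1,C9 diisopropylsilylene acetal (siladioxane) of 23 | C=C1C(=O)O[C@@H]2[C@H]1C[C@@H](O3)[C@H](C)[C@@](O[Si]3(C(C)C)C(C)C)(C(=O)C[C@@H](C)O[Si](C(C)C)(C(C)C)C(C)C)[C@H]2OC(=O)[C@@H](C)CC
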